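Monday's flask, 15 mM of substrate with 0.75 mM of free catalyst at 25 °C, is to be read at 10 min, and the next step has to be chosen from the options below.

| flask | substrate | free catalyst | temperature | remark | time |
|---|---|---|---|---|---|
| Monday's | 15 mM | 0.75 mM | 25 °C | the very flask that is asked about, followed so far |  |
| Wednesday's | 15 mM | 0.75 mM | 31 °C | run made earlier |  |
| flask | 15 mM | 0.75 mM | 25 °C |  | 10 min |

| run | time / min | target / % | substrate / % |
|---|---|---|---|
| Monday's | 0.500 | 22.6 | 74.5 |
| Monday's | 0.833 | 22.6 | 74.3 |
| Monday's | 1.50 | 23.0 | 74.4 |
| Monday's | 3.00 | 22.6 | 74.0 |
| Monday's | 6.00 | 22.5 | 73.3 |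
| Wednesday's | 0.500 | 18.7 | 79.8 |
| Wednesday's | 0.833 | 18.8 | 79.1 |
| Wednesday's | 1.50 | 19.0 | 79.5 |
| Wednesday's | 3.00 | 19.2 | 79.4 |
| Wednesday's | 6.00 | 19.3 | 79.2 |

(readings scatter by 0.3 percentage points)

- east: change nothing and wait 5.0 min more
- south-east: at 10 min add free catalyst, 100% of the amount charged, then wait 5.0 min
- north-east: at 10 min take out 90% of the target then present, then wait 5.0 min
- north-west: at 10 min raise the temperature by 25 K, then wait 5.0 min

- target taken out counts as made
- additions bring no volume worth counting

* target, in percent of the substrate first charged, at 10 min
* the remedy with the largest gain of target, or "none" below 2 percentage points (east / south-east / north-east / north-west / none)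
* target present, with what was taken out counted in, in percent of the substrate first charged, after south-east
* target present, with what was taken out counted in, in percent of the substrate first charged, after north-east

Monday's target reads 22.6% at 0.500 min and 22.5% at 6.00 min, while the first substrate reading is 74.5%. Two pictures fit such a flat line: an equilibrium, which added catalyst does not move, or a catalyst that has stopped, which added catalyst restarts. The choice of remedy hangs on this, so the reckoning here tries the second picture to see what is at stake.

Suppose substrate falls pseudo-first-order, in proportion to itself and to working catalyst, while the catalyst dies at its own first-order pace. Then the logarithm of substrate charged over substrate left, once the catalyst has died, is in proportion to the catalyst charged. Monday's first reading gives 0.392 mM⁻¹, the reach: that logarithm per unit of catalyst charged. Wednesday's flask, at 31 °C, reads lower, 0.301 mM⁻¹.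

Under this supposition a second equal charge to Monday's flask should take the same share again and leave 55.5% of the substrate. At Monday's first reading target made up 88.6% of the substrate lost, so this reckoning expects about 39.4% of target after south-east and sends the next run there.

The forecast took the first picture: 22.5% now, north-east as best, 22.4% after south-east and 37.3% after north-east, with the words “Extra catalyst should gain nothing”.

The steps behind the readings are these.

    catalyst intermediate ⇌ free catalyst + target (K = 0.0150 M, k = 2.70 s⁻¹, Ea = 61.0 kJ mol⁻¹, ΔH = −5.00 kJ mol⁻¹)
    substrate + free catalyst ⇌ catalyst intermediate (K = 71.0 L mol⁻¹, k = 340 L mol⁻¹ s⁻¹, Ea = 44.0 kJ mol⁻¹, ΔH = −13.0 kJ mol⁻¹)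
    target ⇌ isomer of the product (K = 0.150, k = 0.0800 s⁻¹, Ea = 80.0 kJ mol⁻¹, ΔH = −43.0 kJ mol⁻¹)
    free catalyst → spent catalyst (k = 0.260 s⁻¹, Ea = 82.0 kJ mol⁻¹)
    (constants at 25 °C)

The flask gives 22.5% at 10 min, with free catalyst at 0% and spent catalyst at 100% of the catalyst charged. The best remedy is south-east, with a gain of 12 percentage points; it reaches 34.4%, 12 points above the forecast's value and below the reckoned 39.4%, and north-east reaches 25.2%. For a neighbouring flask charged with 0.19 mM of free catalyst, the reach from Monday's first reading predicts 92.8% of the substrate left and 6.38% of target. At 10 min that flask holds 92% of the substrate and 7.18% of target.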